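**Retrosynthetic overview**

1. 23 ⇒ triol 19 + 2 × (Z)-hex-2-enoic acid 21; only the two equatorial hydroxyls (3α, 9α) are acylated, the axial 8α-OH stays free.
2. 19 ⇒ eremophila-9,11-dien-8-one 15: Li/NH3 gives 10α-H and the Δ8-enolate, which is hydroxylated at C9 (α face); a bulky hydride then gives the axial 8α-OH.
3. Ring B (closed second) ⇒ C7–C8 carbonyl-ene closure of the prenyl terminus onto the aldehyde carbon, the counterpart of the farnesyl C1–C10 closure with proton loss to the isopropenyl group.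
4. Ring A (closed first, same flask) ⇒ C5→C10 closure of open-chain trienal 12; the C4 cation is passed on by 1,2-H (C5→C4) and 1,2-Me (C10→C5) shifts, as in the eudesmyl→eremophilyl stage of aristolochene biosynthesis.
5. 12 ⇒ aldehyde 3 (from geranyl acetate) + alkenylzinc from enyne 6 (prenyl bromide + propynyl Grignard); this addition sets C3, and C4, C5, C7, C10, C9 and C8 follow by substrate control.

Assumption: C1–C15 are eremophilane numbers (ring A = C1–C5, C10; ring B = C5–C10; C14 on C5, C15 on C4, isopropenyl C11–C13 on C7), α/β refer to the drawing with C14 β, and the target is (3R,4R,5R,7S,8R,9S,10R)-8-hydroxyeremophil-11-ene-3,9-diyl bis[(2Z)-hex-2-enoate].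

**Route**

Step 1
Reactants: 1 geranyl acetate [(2E)-3,7-dimethylocta-2,6-dien-1-yl acetate]
Product: 3 (2E)-3-methyl-6-oxohex-2-en-1-yl acetate, via ozonide 2 (not isolated)
Conditions: O3 (1.0 equiv), CH2Cl2, −78 °C; then Me2S, −78 °C → rt
Reagents that add atoms: ozone, [O-][O+]=O
Why: Chemoselective ozonolysis: the electron-rich terminal trisubstituted alkene reacts much faster than the 2,3-alkene deactivated by the allylic acetate, and Me2S reduces the ozonide to the aldehyde; no stereocentre is involved and the 2E geometry is kept.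

Step 2
Reactants: 4 prenyl bromide (1-bromo-3-methylbut-2-ene); 5 prop-1-yn-1-ylmagnesium bromide
Product: 6 6-methylhept-5-en-2-yne
Conditions: CuBr·SMe2 (5 mol %), THF, 0 °C → rt
Reagents that add atoms: none
Why: Cu(I)-catalysed SN2 coupling of an alkynyl Grignard reagent with a primary allylic bromide gives the skipped enyne at the unhindered CH2 terminus.

Step 3
Reactants: 6 6-methylhept-5-en-2-yne; 3 (2E)-3-methyl-6-oxohex-2-en-1-yl acetate
Product: 9 (2E,6R,7E)-6-hydroxy-3,7,11-trimethyldodeca-2,7,10-trien-1-yl acetate, via alkenylzirconocene chloride 7 (not isolated), via methyl alkenylzinc 8 (not isolated)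
Conditions: Cp2Zr(H)Cl (1.2 equiv), CH2Cl2, rt; Me2Zn, toluene, −65 °C; (−)-MIB (10 mol %); add 3, −30 → 0 °C; aq NH4Cl
Reagents that add atoms: none
Why: syn-Hydrozirconation (Schwartz reagent, slight excess to equilibrate) puts Zr on the methyl-bearing alkyne carbon and fixes the 7E geometry, and Zr→Zn transmetalation followed by amino-alcohol-catalysed alkenylzinc addition (Wipf/Oppolzer type) delivers the alkenyl group to the Si face of 3, so that C6 (C3 of the target) is R (about 90% ee expected, to be raised by crystallising triol 19).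

Step 4
Reactants: 9 (2E,6R,7E)-6-hydroxy-3,7,11-trimethyldodeca-2,7,10-trien-1-yl acetate
Product: 11 (2E,6R,7E)-6-[(tert-butyldimethylsilyl)oxy]-3,7,11-trimethyldodeca-2,7,10-trien-1-ol, via silyl ether acetate 10 (not isolated)
Conditions: TBSOTf, 2,6-lutidine, CH2Cl2, −78 → 0 °C; then MeOH, K2CO3, rt
Reagents that add atoms: tert-butyldimethylsilyl triflate, CC(C)(C)[Si](C)(C)OS(=O)(=O)C(F)(F)F
Why: The silyl triflate silylates the hindered allylic alcohol, and K2CO3/MeOH then transesterifies the primary allylic acetate in the same flask; the stereocentre is not touched.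

Step 5
Reactants: 11 (2E,6R,7E)-6-[(tert-butyldimethylsilyl)oxy]-3,7,11-trimethyldodeca-2,7,10-trien-1-ol
Product: 12 (2E,6R,7E)-6-[(tert-butyldimethylsilyl)oxy]-3,7,11-trimethyldodeca-2,7,10-trienal
Conditions: MnO2, CH2Cl2, rt
Reagents that add atoms: none
Why: MnO2 oxidises the primary allylic alcohol to the enal without E/Z isomerisation or over-oxidation.

Step 6
Reactants: 12 (2E,6R,7E)-6-[(tert-butyldimethylsilyl)oxy]-3,7,11-trimethyldodeca-2,7,10-trienal
Product: 14 (3R,4R,5R,7S,8R)-3-[(tert-butyldimethylsilyl)oxy]eremophila-9,11-dien-8-ol (8β-OH), via monocyclic Z-enal 13 (not isolated)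
Conditions: MeAlCl2 (2.2 equiv), CH2Cl2 (0.01 M), −78 → −20 °C; then Me2AlCl (2 equiv), → 0 °C; Et3N, aq Rochelle salt
Reagents that add atoms: none
Why: Proposed new method: MeAlCl2 complexation of the β,β-disubstituted enal makes C10 electrophilic and C5 of the 7E-alkene attacks it through a chair (C14 methyl and H-5 axial, OTBS axial so that it does not eclipse the C4 methyl and only H-5 is aligned with the C4 cation); the cation/aluminium-enolate zwitterion then relays by antiperiplanar, suprafacial 1,2-H (H-5 → C4 α face, giving 4β-Me) and enolate-pushed 1,2-Me (C10 → C5 β face) shifts that regenerate the enal, and the Lewis-acid-equilibrated Z-enal 13 closes ring B by a type-I carbonyl-ene reaction with the new isopropenyl group equatorial and anti to the axial C14 methyl (7α; the C8 configuration is erased in step 7); the closest known reactions are Snider's alkylaluminium-chloride-induced additions of alkenes to enones and enals that end with two 1,2-shifts, and the neral → isopiperitenol and citronellal → isopulegol ene cyclisations.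

Step 7
Reactants: 14 (3R,4R,5R,7S,8R)-3-[(tert-butyldimethylsilyl)oxy]eremophila-9,11-dien-8-ol
Product: 15 (3R,4R,5R,7S)-3-[(tert-butyldimethylsilyl)oxy]eremophila-9,11-dien-8-one
Conditions: MnO2, CH2Cl2, rt
Reagents that add atoms: none
Why: Neutral MnO2 oxidation of the allylic alcohol gives the enone without moving the 11,12-alkene into conjugation, and C7 keeps its equatorial (thermodynamically preferred) isopropenyl group.

Step 8
Reactants: 15 (3R,4R,5R,7S)-3-[(tert-butyldimethylsilyl)oxy]eremophila-9,11-dien-8-one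
Product: 17 (3R,4R,5R,7S,9S,10R)-3-[(tert-butyldimethylsilyl)oxy]-9-hydroxyeremophil-11-en-8-one, via lithium enolate 16 (not isolated)
Conditions: Li (2.1 equiv), t-BuOH (1.0 equiv), NH3/THF, −78 °C; evaporate NH3; (10-camphorsulfonyl)oxaziridine, THF, −78 °C; aq NH4Cl
Reagents that add atoms: (10-camphorsulfonyl)oxaziridine, CC1(C)C2CCC13CS(=O)(=O)N4OC34C2
Why: Stork dissolving-metal reduction protonates C10 axially to the trans-fused Δ8-enolate (10α-H, all other substituents equatorial), and Davis hydroxylation of this regiodefined enolate occurs on the α face, anti to the syn-axial C14 methyl, giving the equatorial 9α-OH (as in the 4α-functionalisation of reduced steroidal 4-en-3-ones).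

Step 9
Reactants: 17 (3R,4R,5R,7S,9S,10R)-3-[(tert-butyldimethylsilyl)oxy]-9-hydroxyeremophil-11-en-8-one
Product: 18 (3R,4R,5R,7S,8R,9S,10R)-3-[(tert-butyldimethylsilyl)oxy]eremophil-11-ene-8,9-diol
Conditions: L-Selectride (2.5 equiv), THF, −78 °C; aq NH4Cl
Reagents that add atoms: none
Why: The bulky trialkylborohydride attacks the cyclohexanone equatorially (β face), giving the axial 8α-alcohol cis to the 9α-OH.

Step 10
Reactants: 18 (3R,4R,5R,7S,8R,9S,10R)-3-[(tert-butyldimethylsilyl)oxy]eremophil-11-ene-8,9-diol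
Product: 19 (3R,4R,5R,7S,8R,9S,10R)-eremophil-11-ene-3,8,9-triol
Conditions: TBAF, THF, rt → 45 °C
Reagents that add atoms: none
Why: Fluoride cleaves the Si–O bond; no stereocentre is affected.

Step 11
Reactants: 20 hex-2-ynoic acid
Product: 21 (2Z)-hex-2-enoic acid
Conditions: H2 (1 atm), Lindlar catalyst, quinoline, EtOAc, rt
Reagents that add atoms: none
Why: Lindlar syn-semihydrogenation of the alkyne gives the Z-alkene.

Step 12
Reactants: 19 (3R,4R,5R,7S,8R,9S,10R)-eremophil-11-ene-3,8,9-triol; 21 (2Z)-hex-2-enoic acid (2.2 equiv)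
Product: 23 (3R,4R,5R,7S,8R,9S,10R)-8-hydroxyeremophil-11-ene-3,9-diyl bis[(2Z)-hex-2-enoate] (CNP0420276.1), via O-acylisourea 22 (not isolated)
Conditions: EDC·HCl (2.4 equiv), DMAP (0.2 equiv), CH2Cl2, 0 °C
Reagents that add atoms: none
Why: Steglich (carbodiimide/DMAP) acylation takes the two equatorial hydroxyls (3α, 9α) while the axial 8α-OH, flanked by C7 and the new C9 ester, stays free (a misplaced 8-ester would move to the equatorial 9-position by 1,2-acyl shift), and 0 °C with little DMAP limits Z→E isomerisation.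

**Compound list**

1 | geranyl acetate, (2E)-3,7-dimethylocta-2,6-dien-1-yl acetate | CC(=O)OC/C=C(\C)CCC=C(C)C | starting material
2 | (2E)-5-(5,5-dimethyl-1,2,4-trioxolan-3-yl)-3-methylpent-2-en-1-yl acetate (ozonide) | CC(=O)OC/C=C(\C)CCC1OOC(C)(C)O1 | intermediate (not isolated)
3 | (2E)-3-methyl-6-oxohex-2-en-1-yl acetate | CC(=O)OC/C=C(\C)CCC=O | intermediate
4 | prenyl bromide, 1-bromo-3-methylbut-2-ene | CC(C)=CCBr | starting material
5 | prop-1-yn-1-ylmagnesium bromide | CC#C[Mg]Br | starting material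
6 | 6-methylhept-5-en-2-yne | CC#CCC=C(C)C | intermediate
7 | chlorobis(cyclopentadienyl)[(2E)-6-methylhepta-2,5-dien-2-yl]zirconium | C/C(=C\CC=C(C)C)[Zr](Cl)(C1C=CC=C1)C1C=CC=C1 | intermediate (not isolated)
8 | methyl[(2E)-6-methylhepta-2,5-dien-2-yl]zinc | C/C(=C\CC=C(C)C)[Zn]C | intermediate (not isolated)
9 | (2E,6R,7E)-6-hydroxy-3,7,11-trimethyldodeca-2,7,10-trien-1-yl acetate | CC(=O)OC/C=C(\C)CC[C@@H](O)/C(C)=C/CC=C(C)C | intermediate
10 | (2E,6R,7E)-6-[(tert-butyldimethylsilyl)oxy]-3,7,11-trimethyldodeca-2,7,10-trien-1-yl acetate | CC(=O)OC/C=C(\C)CC[C@@H](O[Si](C)(C)C(C)(C)C)/C(C)=C/CC=C(C)C | intermediate (not isolated)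
11 | (2E,6R,7E)-6-[(tert-butyldimethylsilyl)oxy]-3,7,11-trimethyldodeca-2,7,10-trien-1-ol | OC/C=C(\C)CC[C@@H](O[Si](C)(C)C(C)(C)C)/C(C)=C/CC=C(C)C | intermediate
12 | (2E,6R,7E)-6-[(tert-butyldimethylsilyl)oxy]-3,7,11-trimethyldodeca-2,7,10-trienal | O=C/C=C(\C)CC[C@@H](O[Si](C)(C)C(C)(C)C)/C(C)=C/CC=C(C)C | intermediate
13 | (2Z)-2-[(2R,3R,4R)-4-[(tert-butyldimethylsilyl)oxy]-2,3-dimethyl-2-(3-methylbut-2-en-1-yl)cyclohexylidene]acetaldehyde | CC(C)=CC[C@]1(C)[C@@H](C)[C@H](O[Si](C)(C)C(C)(C)C)CC/C1=C/C=O | intermediate (not isolated)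
14 | (3R,4R,5R,7S,8R)-3-[(tert-butyldimethylsilyl)oxy]eremophila-9,11-dien-8-ol (3α-OTBS, 4β,5β-dimethyl, 7α-isopropenyl, 8β-OH) | C=C(C)[C@@H]1C[C@]2(C)[C@@H](C)[C@H](O[Si](C)(C)C(C)(C)C)CCC2=C[C@H]1O | intermediate
15 | (3R,4R,5R,7S)-3-[(tert-butyldimethylsilyl)oxy]eremophila-9,11-dien-8-one | C=C(C)[C@@H]1C[C@]2(C)[C@@H](C)[C@H](O[Si](C)(C)C(C)(C)C)CCC2=CC1=O | intermediate
16 | lithium 3α-[(tert-butyldimethylsilyl)oxy]-10αH-eremophila-8,11-dien-8-olate | C=C(C)[C@@H]1C[C@]2(C)[C@@H](C)[C@H](O[Si](C)(C)C(C)(C)C)CC[C@H]2C=C1[O-].[Li+] | intermediate (not isolated)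
17 | (3R,4R,5R,7S,9S,10R)-3-[(tert-butyldimethylsilyl)oxy]-9-hydroxyeremophil-11-en-8-one | C=C(C)[C@@H]1C[C@]2(C)[C@@H](C)[C@H](O[Si](C)(C)C(C)(C)C)CC[C@H]2[C@H](O)C1=O | intermediate
18 | (3R,4R,5R,7S,8R,9S,10R)-3-[(tert-butyldimethylsilyl)oxy]eremophil-11-ene-8,9-diol | C=C(C)[C@@H]1C[C@]2(C)[C@@H](C)[C@H](O[Si](C)(C)C(C)(C)C)CC[C@H]2[C@H](O)[C@@H]1O | intermediate
19 | (3R,4R,5R,7S,8R,9S,10R)-eremophil-11-ene-3,8,9-triol | C=C(C)[C@@H]1C[C@]2(C)[C@@H](C)[C@H](O)CC[C@H]2[C@H](O)[C@@H]1O | intermediate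
20 | hex-2-ynoic acid | CCCC#CC(=O)O | starting material
21 | (2Z)-hex-2-enoic acid | CCC/C=C\C(=O)O | intermediate
22 | O-[(2Z)-hex-2-enoyl]-N-[3-(dimethylamino)propyl]-N′-ethylisourea | CCC/C=C\C(=O)OC(=NCC)NCCCN(C)C | intermediate (not isolated)
23 | (3R,4R,5R,7S,8R,9S,10R)-8-hydroxyeremophil-11-ene-3,9-diyl bis[(2Z)-hex-2-enoate] | C=C(C)[C@@H]1C[C@]2(C)[C@@H](C)[C@H](OC(=O)/C=C\CCC)CC[C@H]2[C@H](OC(=O)/C=C\CCC)[C@@H]1O | target

**Step count and risks**

Total: 12 steps. Longest linear sequence: 10 steps (1, 3, 4, 5, 6, 7, 8, 9, 10, 12); steps 2 and 11 are side branches.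

Most likely to fail:

1. Step 6 (one-flask double cyclisation). The C5 cation may take a hydride from the doubly allylic C6 instead of the methyl group from C10. The OTBS group may sit equatorial in the closing chair, which aligns H-3 and leads to the C3-epimeric series or a 3-ketone. The regenerated enal may not reach the Z form needed for ring B. Fallback: close the ten-membered ring first. Setting out from enal 12, ene-type chlorination of the terminal prenyl group (NCS, cat. PhSeCl, CH2Cl2) gives the allylic chloride (2E,6R,7E)-10-chloro-6-[(tert-butyldimethylsilyl)oxy]-3,7,11-trimethyldodeca-2,7,11-trienal F1. CrCl2-mediated intramolecular Nozaki–Hiyama allylation of the aldehyde (THF, high dilution) gives the germacrane-type (2E,6R,7E)-6-[(tert-butyldimethylsilyl)oxy]-3,7-dimethyl-10-(prop-1-en-2-yl)cyclodeca-2,7-dien-1-ol F2, and Dess–Martin oxidation gives (2E,6R,7E)-6-[(tert-butyldimethylsilyl)oxy]-3,7-dimethyl-10-(prop-1-en-2-yl)cyclodeca-2,7-dien-1-one F3 (both as C10 epimers). In F3 the enone geometry is locked by the ring and C6 is no longer flanked by two alkenes. MeAlCl2 then runs the same C5→C10 closure and 1,2-H/1,2-Me shifts transannularly (DBU afterwards to bring C7 to the equatorial epimer if needed) and gives enone 15, where the route is re-joined.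

2. Step 3 (regiochemistry of hydrozirconation of a methyl alkyne; enantioselectivity with an unbranched aldehyde). Fallback: separate C–C bond formation from stereocontrol. Setting out from enyne 6, hydrozirconation followed by iodine gives (2E)-2-iodo-6-methylhepta-2,5-diene F4, which is purified from its regioisomer. Nozaki–Hiyama–Kishi coupling with aldehyde 3 (CrCl2, cat. NiCl2, DMF) gives racemic (2E,7E)-6-hydroxy-3,7,11-trimethyldodeca-2,7,10-trien-1-yl acetate F5. Dess–Martin oxidation gives (2E,7E)-3,7,11-trimethyl-6-oxododeca-2,7,10-trien-1-yl acetate F6, and (S)-Me-CBS/catecholborane reduction of this α-methyl enone returns the (6R)-alcohol 9.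

3. Step 12 (Z→E isomerisation of the enoate under DMAP; over-acylation at O8). Fallback: form the Z-alkenes after the ester bonds. Setting out from triol 19 and hex-2-ynoic acid 20, DIC/cat. DMAP esterification of the two equatorial hydroxyls gives (3R,4R,5R,7S,8R,9S,10R)-8-hydroxyeremophil-11-ene-3,9-diyl bis(hex-2-ynoate) F7. Lindlar semihydrogenation (Pd/CaCO3–Pb, quinoline, H2), which leaves the isopropenyl group alone, gives target 23.

**Further compounds**

F1 | step 6 | (2E,6R,7E)-10-chloro-6-[(tert-butyldimethylsilyl)oxy]-3,7,11-trimethyldodeca-2,7,11-trienal (C10 epimers) | O=C/C=C(\C)CC[C@@H](O[Si](C)(C)C(C)(C)C)/C(C)=C/CC(Cl)C(C)=C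
F2 | step 6 | (2E,6R,7E)-6-[(tert-butyldimethylsilyl)oxy]-3,7-dimethyl-10-(prop-1-en-2-yl)cyclodeca-2,7-dien-1-ol (C1/C10 epimers) | C=C(C)C1C/C=C(\C)[C@H](O[Si](C)(C)C(C)(C)C)CC/C(C)=C/C1O
F3 | step 6 | (2E,6R,7E)-6-[(tert-butyldimethylsilyl)oxy]-3,7-dimethyl-10-(prop-1-en-2-yl)cyclodeca-2,7-dien-1-one (C10 epimers) | C=C(C)C1C/C=C(\C)[C@H](O[Si](C)(C)C(C)(C)C)CC/C(C)=C/C1=O
F4 | step 3 | (2E)-2-iodo-6-methylhepta-2,5-diene | C/C(I)=C\CC=C(C)C
F5 | step 3 | rac-(2E,7E)-6-hydroxy-3,7,11-trimethyldodeca-2,7,10-trien-1-yl acetate | CC(=O)OC/C=C(\C)CCC(O)/C(C)=C/CC=C(C)C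
F6 | step 3 | (2E,7E)-3,7,11-trimethyl-6-oxododeca-2,7,10-trien-1-yl acetate | CC(=O)OC/C=C(\C)CCC(=O)/C(C)=C/CC=C(C)C
F7 | step 12 | (3R,4R,5R,7S,8R,9S,10R)-8-hydroxyeremophil-11-ene-3,9-diyl bis(hex-2-ynoate) | C=C(C)[C@@H]1C[C@]2(C)[C@@H](C)[C@H](OC(=O)C#CCCC)CC[C@H]2[C@H](OC(=O)C#CCCC)[C@@H]1O
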